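**Retrosynthetic overview**

1. The target is an achiral tridepside of three orcinol-type benzene rings: ring A (2-hydroxy-4-methoxy-6-methylbenzoyl), ring B (central 2-hydroxy-6-methylbenzoyl, acylated by A at its 4-O) and ring C (methyl 2-methoxy-6-methylbenzoate, acylated by B at its 4-O). No ring is formed in the route; all three arenes are bought (methyl orsellinate twice, orcinol once).
2. Key disconnection: the C–C bond between C1 of ring B and the carbonyl carbon of the B→C ester. That carbon is carried in as the formyl carbon of the ring-C aryl formate and joined to ring-B C1 (as aryl iodide) by a Pd-catalysed aryloxycarbonylation without CO gas, in effect a three-component union ArI + CO + Ar'OH.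
3. Enabling feature: the B–C link is an Ar–C(=O)–OAr' unit whose single carbonyl carbon sits between an sp2 carbon (ring-B C1, flanked by C2–O and C6–CH3, para to C4–O) and the acidic 4-O of ring C (para to CO2Me). Because C1 is para to the oxygen that will carry ring A, para-iodination of an orcinol mono-carbonate places the iodine exactly there.
4. Second disconnection: the A→B ester, by mixed-anhydride acylation of the free phenol of the iodinated ring-B unit. The ring-B C2 oxygen travels as a benzyl carbonate and the ring-A C2 oxygen as a benzyl ether; both fall in one final hydrogenolysis.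
5. Rings A and C both come from methyl orsellinate by complementary O-alkylation (free 4-OH first, chelated 2-OH second).

Key step: step 11

Remark: the target has no stereocentre and no stereogenic double bond, so it is a single achiral compound and no step has to control configuration.

**Route**

Step 1
Reactants: 1 methyl orsellinate (methyl 2,4-dihydroxy-6-methylbenzoate)
Product: 2 methyl 4-(benzyloxy)-2-hydroxy-6-methylbenzoate
Conditions: BnBr (1.05 equiv), K2CO3 (1.1 equiv), acetone, reflux
Reagents that add atoms: benzyl bromide, BrCc1ccccc1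
Why: Williamson ether synthesis, in which the 2-OH is hydrogen-bonded to the ester carbonyl and much less nucleophilic, so one equivalent of benzyl bromide should alkylate only the 4-OH.

Step 2
Reactants: 2 methyl 4-(benzyloxy)-2-hydroxy-6-methylbenzoate
Product: 3 methyl 4-(benzyloxy)-2-methoxy-6-methylbenzoate
Conditions: MeI (3 equiv), K2CO3, DMF, 60 °C
Reagents that add atoms: iodomethane, CI
Why: Williamson ether synthesis under forcing conditions (polar aprotic solvent, excess MeI, heat) should alkylate the remaining chelated 2-OH.

Step 3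
Reactants: 3 methyl 4-(benzyloxy)-2-methoxy-6-methylbenzoate
Product: 4 methyl 4-hydroxy-2-methoxy-6-methylbenzoate
Conditions: H2 (1 atm), 10% Pd/C, EtOAc–MeOH, rt
Reagents that add atoms: none
Why: Catalytic hydrogenolysis of a benzyl aryl ether should free the 4-OH while the methyl ester and methyl ether stay inert.

Step 4
Reactants: 4 methyl 4-hydroxy-2-methoxy-6-methylbenzoate
Product: 5 methyl 4-(formyloxy)-2-methoxy-6-methylbenzoate
Conditions: HCO2H/Ac2O (premixed, 60 °C, 1 h), then 4, NaOAc (cat.), toluene, 0 °C to rt
Reagents that add atoms: formic acid, O=CO, delivered as acetic formic anhydride, CC(=O)OC=O, made in the flask with acetic anhydride, CC(=O)OC(C)=O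
Why: O-Formylation of a phenol with acetic formic anhydride should transfer the formyl group, the more electrophilic acyl group of the mixed anhydride, as in the usual preparation of electron-poor aryl formates used as CO carriers.

Step 5
Reactants: 1 methyl orsellinate
Product: 6 methyl 2-hydroxy-4-methoxy-6-methylbenzoate
Conditions: MeI (1.1 equiv), K2CO3 (1.1 equiv), acetone, reflux
Reagents that add atoms: iodomethane, CI
Why: Regioselective Williamson methylation should take place at the non-chelated 4-OH for the same reason as in step 1.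

Step 6
Reactants: 6 methyl 2-hydroxy-4-methoxy-6-methylbenzoate
Product: 7 methyl 2-(benzyloxy)-4-methoxy-6-methylbenzoate
Conditions: BnBr (1.5 equiv), K2CO3, DMF, 70 °C
Reagents that add atoms: benzyl bromide, BrCc1ccccc1
Why: Williamson benzylation under forcing conditions should mask the chelated 2-OH as a hydrogenolysable ether.

Step 7
Reactants: 7 methyl 2-(benzyloxy)-4-methoxy-6-methylbenzoate
Product: 8 2-(benzyloxy)-4-methoxy-6-methylbenzoic acid
Conditions: KOH, DMSO–H2O, 90 °C; then aq. HCl, 0 °C
Reagents that add atoms: potassium hydroxide, [K+].[OH-]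
Why: Saponification of a di-ortho-substituted benzoate with poorly solvated hydroxide in hot aqueous DMSO should cleave the hindered ester while the benzyl and methyl ethers survive the base.

Step 8
Reactants: 9 orcinol (5-methylbenzene-1,3-diol)
Product: 10 benzyl (3-hydroxy-5-methylphenyl) carbonate
Conditions: 9 (3 equiv), CbzCl (1 equiv), pyridine (1.1 equiv), CH2Cl2–THF, 0 °C
Reagents that add atoms: benzyl chloroformate, O=C(Cl)OCc1ccccc1
Why: Schotten–Baumann-type mono-O-acylation of a symmetric diphenol, with excess cheap, water-soluble orcinol to suppress the bis-carbonate, should desymmetrise ring B.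

Step 9
Reactants: 10 benzyl (3-hydroxy-5-methylphenyl) carbonate
Product: 11 benzyl (5-hydroxy-2-iodo-3-methylphenyl) carbonate
Conditions: NIS (1.0 equiv), TsOH·H2O (10 mol%), MeCN, 0 °C to rt
Reagents that add atoms: N-iodosuccinimide, O=C1CCC(=O)N1I
Why: Electrophilic aromatic iodination with acid-activated NIS goes para to a free phenol OH, and since the other oxygen is deactivated as a carbonate the iodine should enter at the carbon between OCbz and CH3, the future C1 of ring B.

Step 10
Reactants: 8 2-(benzyloxy)-4-methoxy-6-methylbenzoic acid; 11 benzyl (5-hydroxy-2-iodo-3-methylphenyl) carbonate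
Product: 13 3-{[(benzyloxy)carbonyl]oxy}-4-iodo-5-methylphenyl 2-(benzyloxy)-4-methoxy-6-methylbenzoate, via mixed trifluoroacetic anhydride 12 (not isolated)
Conditions: 8 (1.1 equiv), TFAA (3 equiv), toluene, rt, 15 min; then 11, rt
Reagents that add atoms: trifluoroacetic anhydride, O=C(OC(=O)C(F)(F)F)C(F)(F)F (its atoms appear only in intermediate 12; none remain in 13)
Why: Mixed-anhydride esterification with trifluoroacetic anhydride, the usual way to esterify 2,6-disubstituted benzoic acids with phenols, should acylate the only free and unhindered OH of 11, and the acidic medium leaves the benzyl carbonate, benzyl ether and aryl iodide untouched.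

Step 11
Reactants: 13 3-{[(benzyloxy)carbonyl]oxy}-4-iodo-5-methylphenyl 2-(benzyloxy)-4-methoxy-6-methylbenzoate; 5 methyl 4-(formyloxy)-2-methoxy-6-methylbenzoate
Product: 15 methyl 4-{[2-{[(benzyloxy)carbonyl]oxy}-4-{[2-(benzyloxy)-4-methoxy-6-methylbenzoyl]oxy}-6-methylbenzoyl]oxy}-2-methoxy-6-methylbenzoate, via carbon monoxide 14 (not isolated), via ring-C phenol 4 (not isolated)
Conditions: 5 (2 equiv), Pd(OAc)2 (5 mol%), P(t-Bu)3·HBF4 (20 mol%), Et3N (2.5 equiv), MeCN, 80 °C, sealed vessel
Reagents that add atoms: none
Why: Triethylamine should split formate 5 into carbon monoxide and the phenoxide of 4; Pd(0) adds oxidatively to the C–I bond of 13, CO inserts into the aryl–Pd bond (this makes the bond between ring-B C1 and the carbonyl carbon, the former formyl carbon of 5), and the phenoxide of 4 closes the ester by C–O reductive elimination from the acyl–palladium species. The closest known reaction type is the palladium-catalysed esterification of aryl halides with aryl formates without external CO, a variant of the three-component aryloxycarbonylation ArX + CO + Ar'OH. No ring is closed and no stereocentre is formed. The step needs one reacting C–I bond and one reacting phenol: 13 has a single iodide, and the phenoxide of 4 is the only free phenol because the ring-A and ring-B hydroxyls are masked as benzyl ether and benzyl carbonate. The existing aryl ester and the new one are 2,6-disubstituted benzoates, too hindered for transesterification by the phenoxide, and the bulky monodentate phosphine should accept the di-ortho-substituted iodide while disfavouring ionisation of the benzyl carbonate.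

Step 12
Reactants: 15 methyl 4-{[2-{[(benzyloxy)carbonyl]oxy}-4-{[2-(benzyloxy)-4-methoxy-6-methylbenzoyl]oxy}-6-methylbenzoyl]oxy}-2-methoxy-6-methylbenzoate
Product: 16 methyl 4-{[2-hydroxy-4-[(2-hydroxy-4-methoxy-6-methylbenzoyl)oxy]-6-methylbenzoyl]oxy}-2-methoxy-6-methylbenzoate (target, CNP0106353.0)
Conditions: H2 (1 atm), 10% Pd/C, EtOAc, rt
Reagents that add atoms: none
Why: Catalytic hydrogenolysis should cleave the ring-A benzyl ether and the ring-B benzyl carbonate (the latter with loss of CO2) in one operation, while the aryl esters and the methyl ester are inert and no halogen remains to be reduced.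

**Compound list**

1 | methyl orsellinate (methyl 2,4-dihydroxy-6-methylbenzoate) | COC(=O)c1c(C)cc(O)cc1O | starting material
2 | methyl 4-(benzyloxy)-2-hydroxy-6-methylbenzoate | COC(=O)c1c(C)cc(OCc2ccccc2)cc1O | intermediate
3 | methyl 4-(benzyloxy)-2-methoxy-6-methylbenzoate | COC(=O)c1c(C)cc(OCc2ccccc2)cc1OC | intermediate
4 | methyl 4-hydroxy-2-methoxy-6-methylbenzoate | COC(=O)c1c(C)cc(O)cc1OC | intermediate
5 | methyl 4-(formyloxy)-2-methoxy-6-methylbenzoate | COC(=O)c1c(C)cc(OC=O)cc1OC | intermediate
6 | methyl 2-hydroxy-4-methoxy-6-methylbenzoate | COC(=O)c1c(C)cc(OC)cc1O | intermediate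
7 | methyl 2-(benzyloxy)-4-methoxy-6-methylbenzoate | COC(=O)c1c(C)cc(OC)cc1OCc1ccccc1 | intermediate
8 | 2-(benzyloxy)-4-methoxy-6-methylbenzoic acid | OC(=O)c1c(C)cc(OC)cc1OCc1ccccc1 | intermediate
9 | orcinol (5-methylbenzene-1,3-diol) | Cc1cc(O)cc(O)c1 | starting material
10 | benzyl (3-hydroxy-5-methylphenyl) carbonate | O=C(OCc1ccccc1)Oc1cc(C)cc(O)c1 | intermediate
11 | benzyl (5-hydroxy-2-iodo-3-methylphenyl) carbonate | O=C(OCc1ccccc1)Oc1cc(O)cc(C)c1I | intermediate
12 | 2-(benzyloxy)-4-methoxy-6-methylbenzoic trifluoroacetic anhydride | O=C(OC(=O)C(F)(F)F)c1c(C)cc(OC)cc1OCc1ccccc1 | intermediate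
13 | 3-{[(benzyloxy)carbonyl]oxy}-4-iodo-5-methylphenyl 2-(benzyloxy)-4-methoxy-6-methylbenzoate | O=C(OCc1ccccc1)Oc1cc(OC(=O)c2c(C)cc(OC)cc2OCc2ccccc2)cc(C)c1I | intermediate
14 | carbon monoxide | [C-]#[O+] | intermediate
15 | methyl 4-{[2-{[(benzyloxy)carbonyl]oxy}-4-{[2-(benzyloxy)-4-methoxy-6-methylbenzoyl]oxy}-6-methylbenzoyl]oxy}-2-methoxy-6-methylbenzoate | COC(=O)c1c(C)cc(OC(=O)c2c(C)cc(OC(=O)c3c(C)cc(OC)cc3OCc3ccccc3)cc2OC(=O)OCc2ccccc2)cc1OC | intermediate
16 | methyl 4-{[2-hydroxy-4-[(2-hydroxy-4-methoxy-6-methylbenzoyl)oxy]-6-methylbenzoyl]oxy}-2-methoxy-6-methylbenzoate | COC(=O)c1c(C)cc(OC(=O)c2c(C)cc(OC(=O)c3c(C)cc(OC)cc3O)cc2O)cc1OC | target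

**Step count and risks**

Total step count: 12.
Longest linear sequence: 6 steps (steps 1, 2, 3, 4, 11, 12; the ring-A branch, steps 5, 6, 7, 10, 11, 12, is equally long).

Steps most likely to fail:

1. Step 11. Oxidative addition and CO insertion at the aryl carbon with two ortho substituents may be slower than escape of CO from solution and reduction of the C–I bond, so the iodide would be consumed without ester formation. Transfer of the benzyl carbonate to the phenoxide would be a second drain. The fallback is the classical acyl-transfer route without carbonylation; it sets out from 1, uses 4 and 8, and comes back to the route at 16.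
   - 1 would be benzylated at both hydroxyls (BnBr, K2CO3, DMF, 70 °C) to methyl 2,4-bis(benzyloxy)-6-methylbenzoate F1, then saponified (KOH, DMSO–H2O, 90 °C; aq. HCl) to 2,4-bis(benzyloxy)-6-methylbenzoic acid F2.
   - Activation with TFAA in toluene to 2,4-bis(benzyloxy)-6-methylbenzoic trifluoroacetic anhydride F3 and addition of phenol 4 should give methyl 4-{[2,4-bis(benzyloxy)-6-methylbenzoyl]oxy}-2-methoxy-6-methylbenzoate F4.
   - Hydrogenolysis (H2, Pd/C, EtOAc) should give methyl 4-[(2,4-dihydroxy-6-methylbenzoyl)oxy]-2-methoxy-6-methylbenzoate F5.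
   - Because the 2-OH of F5 is chelated, acylation with 8 and TFAA (via 12) should occur only at the 4-OH and give methyl 4-{[4-{[2-(benzyloxy)-4-methoxy-6-methylbenzoyl]oxy}-2-hydroxy-6-methylbenzoyl]oxy}-2-methoxy-6-methylbenzoate F6.
   - A final hydrogenolysis (H2, Pd/C, EtOAc) should give 16.

2. Step 9. The iodination may show poor para/ortho selectivity relative to the free hydroxyl, or run on to di-iodination. The fallback sets out from 9 and comes back at 13; it iodinates before desymmetrisation and tells the two hydroxyls apart by hindrance instead of by electronic direction.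
   - 9 would be iodinated while still symmetric (ICl, Et2O, 0 °C), where the two positions para to a hydroxyl are equivalent, to give 4-iodo-5-methylbenzene-1,3-diol F7.
   - Acylation with 8 and TFAA (via 12) should take place at the hydroxyl para to iodine, which has two free ortho positions, and give 3-hydroxy-4-iodo-5-methylphenyl 2-(benzyloxy)-4-methoxy-6-methylbenzoate F8.
   - The remaining hydroxyl next to iodine would then be converted into the benzyl carbonate (CbzCl, pyridine, CH2Cl2, 0 °C) to reach 13.

3. Step 10. O-Trifluoroacetylation of the electron-poor iodophenol may outrun the slow transfer of the hindered aroyl group, or the acid may cleave the ortho benzyl ether. The fallback sets out from 8 and comes back at 13; it replaces the acidic mixed-anhydride activation with a base-mediated acyl chloride acylation.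
   - 8 would be converted with oxalyl chloride and catalytic DMF in CH2Cl2 into 2-(benzyloxy)-4-methoxy-6-methylbenzoyl chloride F9.
   - F9 would be coupled with 11 under nucleophilic catalysis (Et3N, DMAP cat., CH2Cl2, 0 °C to rt) to give 13.

**Further compounds**

F1 | step 11 | methyl 2,4-bis(benzyloxy)-6-methylbenzoate | COC(=O)c1c(C)cc(OCc2ccccc2)cc1OCc1ccccc1
F2 | step 11 | 2,4-bis(benzyloxy)-6-methylbenzoic acid | OC(=O)c1c(C)cc(OCc2ccccc2)cc1OCc1ccccc1
F3 | step 11 | 2,4-bis(benzyloxy)-6-methylbenzoic trifluoroacetic anhydride | O=C(OC(=O)C(F)(F)F)c1c(C)cc(OCc2ccccc2)cc1OCc1ccccc1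
F4 | step 11 | methyl 4-{[2,4-bis(benzyloxy)-6-methylbenzoyl]oxy}-2-methoxy-6-methylbenzoate | COC(=O)c1c(C)cc(OC(=O)c2c(C)cc(OCc3ccccc3)cc2OCc2ccccc2)cc1OC
F5 | step 11 | methyl 4-[(2,4-dihydroxy-6-methylbenzoyl)oxy]-2-methoxy-6-methylbenzoate | COC(=O)c1c(C)cc(OC(=O)c2c(C)cc(O)cc2O)cc1OC
F6 | step 11 | methyl 4-{[4-{[2-(benzyloxy)-4-methoxy-6-methylbenzoyl]oxy}-2-hydroxy-6-methylbenzoyl]oxy}-2-methoxy-6-methylbenzoate | COC(=O)c1c(C)cc(OC(=O)c2c(C)cc(OC(=O)c3c(C)cc(OC)cc3OCc3ccccc3)cc2O)cc1OC
F7 | step 9 | 4-iodo-5-methylbenzene-1,3-diol | Cc1cc(O)cc(O)c1I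
F8 | step 9 | 3-hydroxy-4-iodo-5-methylphenyl 2-(benzyloxy)-4-methoxy-6-methylbenzoate | Oc1cc(OC(=O)c2c(C)cc(OC)cc2OCc2ccccc2)cc(C)c1I
F9 | step 10 | 2-(benzyloxy)-4-methoxy-6-methylbenzoyl chloride | O=C(Cl)c1c(C)cc(OC)cc1OCc1ccccc1
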